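The whole route rests on cutting the bond between ring carbon C3 of the benzene ring and the first alkene carbon of the 3-hydroxy-3-methylbutenyl chain. The ring is para-substituted (acrylate at C1, oxygen at C4), so C3 and C5 are equivalent C–H positions ortho to that oxygen. An acetamido group on the oxygen guides the rhodium of [Cp*RhCl2]2 to C3, the alkene of 2-methyl-3-buten-2-ol is joined there as an E-styrene, and the O–N bond is consumed as the oxidant, which uncovers the phenol for the last acylation. The precursor is therefore the N-aryloxyacetamide of methyl (E)-4-hydroxycinnamate; the (S)-3-acetoxybutanoyl unit from the chiral pool is added last.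

Key step: step 3

Remark: the single stereocentre of the target, C3 of the butanoyl unit, has the S configuration and is carried unchanged from (S)-3-hydroxybutanoic acid; the arylboronic acid used in step 1 is assumed to be a catalogue compound.

Step 1
Reactants: 1 (E)-[4-(3-methoxy-3-oxoprop-1-enyl)phenyl]boronic acid (1.8 equiv); 2 N-hydroxyphthalimide (1.0 equiv)
Product: 3 methyl (E)-3-{4-[(1,3-dioxoisoindolin-2-yl)oxy]phenyl}acrylate
Conditions: Cu(OAc)2 (1.0 equiv), pyridine (1.1 equiv), 4 Å MS, ClCH2CH2Cl, open to air (O2 as terminal oxidant), rt
Reagents that add atoms: none
Why: Chan–Lam O-arylation, in which the acidic N-hydroxy imide binds Cu(OAc)2, the aryl group is transferred from boron and the aryl C–O bond forms by reductive elimination from copper, with air returning the copper to the divalent state; the ester and the E-alkene are spectators, and the excess of 1 offsets protodeboronation.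

Step 2
Reactants: 3 methyl (E)-3-{4-[(1,3-dioxoisoindolin-2-yl)oxy]phenyl}acrylate
Product: 5 methyl (E)-3-[4-(acetamidooxy)phenyl]acrylate, via O-arylhydroxylamine 4 (not isolated)
Conditions: N2H4·H2O (1.2 equiv), CH2Cl2/MeOH 9:1, 0 °C to rt; filter, wash with H2O, dry; then Ac2O (1.1 equiv), CH2Cl2, 0 °C
Reagents that add atoms: acetic anhydride, CC(=O)OC(C)=O
Why: Ing–Manske-type hydrazinolysis of the activated N-aryloxy imide should be complete at or below room temperature, well before hydrazine can attack the methyl cinnamate, and the freed O-arylhydroxylamine is N-acetylated at once (amide formation with an anhydride), so the labile free base is never stored.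

Step 3
Reactants: 5 methyl (E)-3-[4-(acetamidooxy)phenyl]acrylate; 6 2-methyl-3-buten-2-ol (3 equiv)
Product: 7 methyl (E)-3-{4-hydroxy-3-[(E)-3-hydroxy-3-methylbut-1-enyl]phenyl}acrylate
Conditions: [Cp*RhCl2]2 (2.5 mol%), CsOAc (0.5 equiv), MeOH, N2, rt to 40 °C
Reagents that add atoms: none
Why: CsOAc converts [Cp*RhCl2]2 into a Cp*Rh acetate species of trivalent rhodium that binds the deprotonated amide nitrogen of 5 and cleaves an ortho C–H bond by acetate-assisted concerted metalation–deprotonation, giving a five-membered rhodacycle (Rh, N, O, C4, C3). The monosubstituted alkene of 6 inserts into the Rh–aryl bond with the aryl group on the CH2 terminus, and syn β-hydride elimination from the new benzylic CH2, the only β-carbon bearing hydrogen since the carbinol carbon is quaternary, gives the E alkene. Reductive elimination of N–H from the rhodium hydride leaves monovalent rhodium, which adds oxidatively into the O–N bond and so returns to the trivalent state; protonolysis by methanol then releases phenol 7 and acetamide, so no external oxidant is needed. The closest known reaction type is the redox-neutral ortho C–H olefination of N-aryloxyacetamides with terminal alkenes under [Cp*RhCl2]2 and an acetate base; no ring is closed and no stereocentre is created, the E geometry being the only stereochemical outcome. Single olefination is secured because C3 and C5 are equivalent and the directing group is destroyed in the same turnover that forms the bond. β-Hydride elimination must outrun β-hydroxide elimination (which would give the prenyl arene) and transfer of the amide to carbon, which is why a weakly basic methanolic medium free of Lewis acids and an excess of 6 are chosen; the 1,2-disubstituted acrylate alkene of 5 is too hindered to compete for insertion.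

Step 4
Reactants: 8 (S)-3-hydroxybutanoic acid
Product: 9 (S)-3-acetoxybutanoic acid
Conditions: AcCl (3 equiv), neat, 0 °C to rt; then H2O, THF, rt; evaporate
Reagents that add atoms: acetyl chloride, CC(=O)Cl
Why: O-Acetylation of a secondary alcohol by an acyl chloride leaves the C3–O bond intact, so the S configuration is retained, and any mixed anhydride formed at the carboxyl group is hydrolysed in the aqueous finish.

Step 5
Reactants: 7 methyl (E)-3-{4-hydroxy-3-[(E)-3-hydroxy-3-methylbut-1-enyl]phenyl}acrylate; 9 (S)-3-acetoxybutanoic acid (1.2 equiv)
Product: 10 methyl (E)-3-{4-{[(3S)-3-acetoxybutanoyl]oxy}-3-[(E)-3-hydroxy-3-methylbut-1-enyl]phenyl}acrylate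
Conditions: N,N'-diisopropylcarbodiimide (1.3 equiv), 4-(dimethylamino)pyridinium 4-toluenesulfonate (0.3 equiv), CH2Cl2, 0 °C to rt
Reagents that add atoms: none
Why: Steglich-type carbodiimide esterification in which the phenol, far more accessible than the tertiary allylic alcohol, takes the acyl group from the O-acylisourea by way of the acylpyridinium, while the buffered pyridinium salt used in place of free amine base should suppress E1cB loss of acetic acid to the crotonate; the stereocentre of 9 is a spectator, so the S configuration passes into 10.

Compound list
1 | (E)-[4-(3-methoxy-3-oxoprop-1-enyl)phenyl]boronic acid | COC(=O)/C=C/c1ccc(B(O)O)cc1 | starting material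
2 | N-hydroxyphthalimide | O=C1N(O)C(=O)c2ccccc21 | starting material
3 | methyl (E)-3-{4-[(1,3-dioxoisoindolin-2-yl)oxy]phenyl}acrylate | COC(=O)/C=C/c1ccc(ON2C(=O)c3ccccc3C2=O)cc1 | intermediate
4 | methyl (E)-3-[4-(aminooxy)phenyl]acrylate | COC(=O)/C=C/c1ccc(ON)cc1 | intermediate
5 | methyl (E)-3-[4-(acetamidooxy)phenyl]acrylate | COC(=O)/C=C/c1ccc(ONC(C)=O)cc1 | intermediate
6 | 2-methyl-3-buten-2-ol | C=CC(C)(C)O | starting material
7 | methyl (E)-3-{4-hydroxy-3-[(E)-3-hydroxy-3-methylbut-1-enyl]phenyl}acrylate | COC(=O)/C=C/c1ccc(O)c(/C=C/C(C)(C)O)c1 | intermediate
8 | (S)-3-hydroxybutanoic acid | C[C@H](O)CC(=O)O | starting material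
9 | (S)-3-acetoxybutanoic acid | C[C@H](OC(C)=O)CC(=O)O | intermediate
10 | methyl (E)-3-{4-{[(3S)-3-acetoxybutanoyl]oxy}-3-[(E)-3-hydroxy-3-methylbut-1-enyl]phenyl}acrylate | COC(=O)/C=C/c1ccc(OC(=O)C[C@H](C)OC(C)=O)c(/C=C/C(C)(C)O)c1 | target

Total step count: 5. Longest linear sequence: 4 steps (steps 1, 2, 3 and 5, from 1 to 10); step 4 is a one-step side branch.

Steps most likely to fail

Step 3. Insertion of the hindered, unactivated alkene may be slower than unproductive loss of the O–N bond. The alkylrhodium intermediate may also collapse by β-hydroxide elimination or by amide transfer to carbon instead of β-hydride elimination. During isolation the ortho-hydroxy allylic alcohol may cyclodehydrate on acidic silica, so base-washed silica is planned. The fallback is a Heck route that sets out from 6. Purchased 4-hydroxy-3-iodobenzaldehyde F1 is condensed with methyl (triphenylphosphoranylidene)acetate (toluene, 80 °C; Wittig reaction, E-selective with the stabilised ylide) to give methyl (E)-3-(4-hydroxy-3-iodophenyl)acrylate F2. F2 is then coupled with 6 in a ligand-free Heck reaction under phase-transfer conditions (Pd(OAc)2, Bu4NCl, NaHCO3, DMF, 60 °C). With this tertiary allylic alcohol that coupling is known to end by β-hydride elimination on the benzylic side and to give the E allylic alcohol. The fallback comes back to the route at 7.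

Step 5. The activated β-acetoxy acyl unit may lose acetic acid by elimination, the O-acylisourea may rearrange to an unreactive N-acylurea before the phenol is acylated, and acyl transfer to the deactivated phenol may be slow. The fallback sets out from 9 and replaces in-flask activation by an isolated acyl chloride. Treatment of 9 with (COCl)2 and catalytic DMF in CH2Cl2 (0 °C to rt) should give (S)-3-acetoxybutanoyl chloride F3. F3 acylates 7 with pyridine (1.5 equiv) in CH2Cl2 at −40 to 0 °C, a base too weak to trigger elimination at that temperature and conditions under which the tertiary alcohol stays untouched. The fallback comes back to the route at 10.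

Step 2. Hydrazine may add to or cleave the cinnamate ester in competition with imide cleavage, and the free O-arylhydroxylamine may decompose during the hand-over to acetylation. The fallback sets out from 1 and avoids both the imide and hydrazine. ipso-Hydroxylation of 1 with aqueous H2O2 in EtOH at rt gives methyl (E)-4-hydroxycinnamate F4, which may also simply be bought. Its potassium salt (KOtBu, MeOH, then DMF) is O-aminated with freshly prepared O-(mesitylsulfonyl)hydroxylamine in CH2Cl2 at 0 °C, an electrophilic amination of a phenoxide. This gives 4, where the fallback re-joins the route, and acetylation as in the second half of step 2 then leads to 5.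

Further compounds
F1 | step 3 | 4-hydroxy-3-iodobenzaldehyde | O=Cc1ccc(O)c(I)c1
F2 | step 3 | methyl (E)-3-(4-hydroxy-3-iodophenyl)acrylate | COC(=O)/C=C/c1ccc(O)c(I)c1
F3 | step 5 | (S)-3-acetoxybutanoyl chloride | C[C@H](OC(C)=O)CC(=O)Cl
F4 | step 2 | methyl (E)-4-hydroxycinnamate | COC(=O)/C=C/c1ccc(O)cc1
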